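## Retrosynthetic overview

1. The target is reached by global desilylation of a protected dihydronaphthalenol; its carbocycle (ring B) is closed last by ring-closing metathesis forming C3'=C4'.
2. The key bond C1'–C2' comes from an intermolecular Evans magnesium-catalysed anti-aldol between biaryl aldehyde 20 and the N-(3-methylbut-3-enoyl)oxazolidinone 25; this sets both stereocentres.
3. The imide is converted to the methyl ketone via a thioester and a cuprate, which leaves the acetyl group of ring A untouched.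
4. Aldehyde 20 comes from Suzuki coupling of naphthyl boronate 14 with bromo-aldehyde 19; 19 derives from 2-bromo-5-iodophenol by ortho-formylation, silylation and Stille vinylation.
5. Ring A comes from a tandem Michael–Claisen annulation of toluate 6 with 4-methoxypent-3-en-2-one. Ring order: naphthalene second ring, then biaryl, then ring B.

Assumption: compounds 1, 7, 15, 21 and 22 are bought as catalogue items; primed locants (C1', C2' …) refer to the dihydronaphthalene half of the target.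

Abbreviations: NpSi = 2-acetyl-3-methylnaphthalen-7-yl whose O1 and O8 are bridged by Si(t-Bu)2 (six-membered O–Si–O ring). ArB = 3-(NpSi)-2-[(triisopropylsilyl)oxy]-6-vinylphenyl. TIPS = triisopropylsilyl, TES = triethylsilyl.

## Route

**Step 1**
Reactants: 1 2-bromo-5-methylphenol
Product: 3 3-bromo-2-hydroxy-6-methylbenzaldehyde, via hydroxymethyl phenol 2 (not isolated)
Conditions: MgCl2, Et3N, (CH2O)n, MeCN, reflux; 1 M HCl
Reagents that add atoms: paraformaldehyde (formaldehyde), C=O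
Why: Casnati–Skattebøl magnesium-phenoxide ortho-formylation is ortho-specific and only C6 is free (the other ortho position carries Br); the benzylic alcohol is oxidised in the flask by a second formaldehyde.

**Step 2**
Reactants: 3 3-bromo-2-hydroxy-6-methylbenzaldehyde
Product: 4 3-bromo-2-methoxy-6-methylbenzaldehyde
Conditions: MeI, K2CO3, DMF, 23 °C
Reagents that add atoms: iodomethane, CI
Why: Williamson O-methylation of the acidic salicylaldehyde phenol.

**Step 3**
Reactants: 4 3-bromo-2-methoxy-6-methylbenzaldehyde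
Product: 5 3-bromo-2-methoxy-6-methylbenzoic acid
Conditions: NaClO2, NaH2PO4, 2-methylbut-2-ene, t-BuOH/H2O, 23 °C
Reagents that add atoms: sodium chlorite, [Na+].[O-]Cl=O
Why: Pinnick oxidation converts the hindered aryl aldehyde to the acid without touching the aryl bromide or benzylic methyl.

**Step 4**
Reactants: 5 3-bromo-2-methoxy-6-methylbenzoic acid
Product: 6 methyl 3-bromo-2-methoxy-6-methylbenzoate
Conditions: MeI, K2CO3, DMF, 23 °C
Reagents that add atoms: iodomethane, CI
Why: SN2 alkylation of the carboxylate works for 2,6-disubstituted benzoic acids where Fischer esterification is slow.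

**Step 5**
Reactants: 6 methyl 3-bromo-2-methoxy-6-methylbenzoate; 7 (E)-4-methoxypent-3-en-2-one
Product: 11 1-(7-bromo-1-hydroxy-8-methoxy-3-methylnaphthalen-2-yl)ethan-1-one, via benzylic lithium 8 (not isolated), via Michael adduct enolate 9 (not isolated), via methoxy diketone 10 (not isolated)
Conditions: LDA (2.2 equiv), THF, −78 °C; then 7, −78 → 23 °C; NH4Cl (aq)
Reagents that add atoms: none
Why: Staunton–Weinreb-type tandem Michael addition/Claisen (Dieckmann) condensation; the laterally lithiated toluate adds to the β-carbon of the enone, the enolate acylates on the ester, and loss of methanol aromatises to the 2-acetyl-3-methyl-1-naphthol.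

**Step 6**
Reactants: 11 1-(7-bromo-1-hydroxy-8-methoxy-3-methylnaphthalen-2-yl)ethan-1-one
Product: 12 1-(7-bromo-1,8-dihydroxy-3-methylnaphthalen-2-yl)ethan-1-one
Conditions: BBr3, CH2Cl2, −78 → 0 °C; H2O
Reagents that add atoms: none
Why: Lewis-acid aryl methyl ether cleavage of the single methoxy group; the ketone and aryl bromide are inert.

**Step 7**
Reactants: 12 1-(7-bromo-1,8-dihydroxy-3-methylnaphthalen-2-yl)ethan-1-one
Product: 13 1-[7-bromo-1,8-(di-tert-butylsilanediyldioxy)-3-methylnaphthalen-2-yl]ethan-1-one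
Conditions: t-Bu2Si(OTf)2, 2,6-lutidine, CH2Cl2, 0 → 23 °C
Reagents that add atoms: di-tert-butylsilyl bis(trifluoromethanesulfonate), CC(C)(C)[Si](OS(=O)(=O)C(F)(F)F)(OS(=O)(=O)C(F)(F)F)C(C)(C)C
Why: Silylene protection; the peri 1,8-diol closes a six-membered O–Si–O ring, masking both phenols with one fluoride-labile group.

**Step 8**
Reactants: 13 1-[7-bromo-1,8-(di-tert-butylsilanediyldioxy)-3-methylnaphthalen-2-yl]ethan-1-one
Product: 14 1-[1,8-(di-tert-butylsilanediyldioxy)-3-methyl-7-(4,4,5,5-tetramethyl-1,3,2-dioxaborolan-2-yl)naphthalen-2-yl]ethan-1-one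
Conditions: B2pin2, PdCl2(dppf) (5 mol%), KOAc, dioxane, 85 °C
Reagents that add atoms: bis(pinacolato)diboron, CC1(C)OB(OC1(C)C)B1OC(C)(C)C(C)(C)O1
Why: Miyaura borylation of the aryl bromide under anhydrous acetate conditions that tolerate the ketone and the silylene.

**Step 9**
Reactants: 15 2-bromo-5-iodophenol
Product: 17 3-bromo-2-hydroxy-6-iodobenzaldehyde, via hydroxymethyl phenol 16 (not isolated)
Conditions: MgCl2, Et3N, (CH2O)n, MeCN, reflux; 1 M HCl
Reagents that add atoms: paraformaldehyde (formaldehyde), C=O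
Why: Casnati–Skattebøl ortho-formylation; with the other ortho position blocked by Br, the formyl group can only enter between OH and the iodide.

**Step 10**
Reactants: 17 3-bromo-2-hydroxy-6-iodobenzaldehyde
Product: 18 3-bromo-6-iodo-2-[(triisopropylsilyl)oxy]benzaldehyde
Conditions: TIPSOTf, 2,6-lutidine, CH2Cl2, 0 → 23 °C
Reagents that add atoms: triisopropylsilyl trifluoromethanesulfonate, CC(C)[Si](OS(=O)(=O)C(F)(F)F)(C(C)C)C(C)C
Why: Silyl ether formation with the reactive triflate covers the hindered phenol with a base-robust, fluoride-labile group.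

**Step 11**
Reactants: 18 3-bromo-6-iodo-2-[(triisopropylsilyl)oxy]benzaldehyde
Product: 19 3-bromo-2-[(triisopropylsilyl)oxy]-6-vinylbenzaldehyde
Conditions: tributyl(vinyl)stannane (1.05 equiv), Pd(PPh3)4 (5 mol%), toluene, 70 °C
Reagents that add atoms: tributyl(vinyl)stannane, C=C[Sn](CCCC)(CCCC)CCCC
Why: Stille coupling under neutral conditions; zerovalent palladium inserts into the carbon–iodine bond ortho to the aldehyde far faster than into the electron-rich, hindered carbon–bromine bond.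

**Step 12**
Reactants: 14 naphthyl pinacol boronate; 19 3-bromo-2-[(triisopropylsilyl)oxy]-6-vinylbenzaldehyde
Product: 20 3-(NpSi)-2-[(triisopropylsilyl)oxy]-6-vinylbenzaldehyde
Conditions: Pd(OAc)2 (5 mol%), SPhos (10 mol%), K3PO4, toluene/H2O 10:1, 60 °C
Reagents that add atoms: none
Why: Suzuki–Miyaura coupling with a biaryl-phosphine ligand suited to 2,2'-dioxygenated biaryls; only one halide remains, so there is no site competition.

**Step 13**
Reactants: 21 3-methylbut-3-enoic acid; 22 (S)-4-benzyloxazolidin-2-one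
Product: 25 (S)-4-benzyl-3-(3-methylbut-3-enoyl)oxazolidin-2-one, via mixed pivalic anhydride 23 (not isolated), via N-lithio oxazolidinone 24 (not isolated)
Conditions: 21, PivCl, Et3N, THF, −78 → 0 °C; then 22/n-BuLi (THF, −78 °C), −78 → 0 °C; NH4Cl (aq)
Reagents that add atoms: none
Why: N-acylation of the lithiated Evans auxiliary by the mixed anhydride at low temperature, which avoids isomerising the β,γ-alkene into conjugation.

**Step 14 (key step)**
Reactants: 20 3-(NpSi)-2-[(triisopropylsilyl)oxy]-6-vinylbenzaldehyde; 25 (S)-4-benzyl-3-(3-methylbut-3-enoyl)oxazolidin-2-one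
Product: 27 (4S)-4-benzyl-3-{(2R)-2-[(S)-hydroxy(ArB)methyl]-3-methylbut-3-enoyl}oxazolidin-2-one, via trimethylsilyl ether 26 (not isolated)
Conditions: 25 (1.5 equiv), MgCl2 (0.3 equiv), Et3N (2.5 equiv), TMSCl (2 equiv), EtOAc, 23 °C, 36 h; then TFA (cat.), MeOH, 0 °C
Reagents that add atoms: none
Why: Evans magnesium-halide-catalysed direct anti-aldol; the Mg-chelated Z-dienolate reacts at its α-carbon with the non-enolisable aldehyde on the face opposite the benzyl group through a boat transition state, and silyl trapping of the aldolate fixes the anti (C1' S, C2' R) pair.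

**Step 15**
Reactants: 27 anti-aldol adduct
Product: 28 (4S)-4-benzyl-3-{(2R)-3-methyl-2-[(S)-(ArB)(triethylsilyloxy)methyl]but-3-enoyl}oxazolidin-2-one
Conditions: TESOTf (1.2 equiv), 2,6-lutidine, CH2Cl2, −78 °C
Reagents that add atoms: triethylsilyl trifluoromethanesulfonate, CC[Si](CC)(CC)OS(=O)(=O)C(F)(F)F
Why: Silylation of the secondary alcohol blocks retro-aldol and β-elimination in the following steps and does not touch either stereocentre.

**Step 16**
Reactants: 28 TES-protected imide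
Product: 29 S-ethyl (2R)-3-methyl-2-[(S)-(ArB)(triethylsilyloxy)methyl]but-3-enethioate
Conditions: EtSH (3 equiv), n-BuLi (2.2 equiv), THF, 0 °C; NH4Cl (aq)
Reagents that add atoms: ethanethiol (as LiSEt), CCS
Why: Acyl transfer to the weakly basic thiolate (Damon-type auxiliary cleavage) is selective for the exocyclic carbonyl and leaves the acidic α-centre intact.

**Step 17**
Reactants: 29 thioester
Product: 30 (3R)-4-methyl-3-[(S)-(ArB)(triethylsilyloxy)methyl]pent-4-en-2-one
Conditions: Me2CuLi (3 equiv; from CuBr·SMe2 and MeLi), Et2O, −78 → −40 °C; NH4Cl/NH3 (aq) at −78 °C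
Reagents that add atoms: lithium dimethylcuprate, [Li+].C[Cu-]C
Why: Cuprate acyl substitution of a thioester gives the methyl ketone and stops there; Gilman reagents do not add to the hindered aryl ketone of ring A and are too weakly basic to epimerise C2'.

**Step 18**
Reactants: 30 acyclic methyl ketone
Product: 31 1-{(1S,2R)-7-(NpSi)-3-methyl-1-[(triethylsilyl)oxy]-8-[(triisopropylsilyl)oxy]-1,2-dihydronaphthalen-2-yl}ethan-1-one
Conditions: second-generation Grubbs catalyst (10 mol%), CH2Cl2 (5 mM), 40 °C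
Reagents that add atoms: none
Why: Ring-closing metathesis between the styrene and the isopropenyl group forms the six-membered ring with its trisubstituted C3'=C4' alkene under neutral conditions, so neither stereocentre is touched.

**Step 19**
Reactants: 31 protected dihydronaphthalenol
Product: 32 1-[(1S,2R)-7-(2-acetyl-1,8-dihydroxy-3-methylnaphthalen-7-yl)-1,8-dihydroxy-3-methyl-1,2-dihydronaphthalen-2-yl]ethan-1-one
Conditions: TBAF/AcOH (1:1, excess), THF, 0 → 23 °C
Reagents that add atoms: none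
Why: Acetic-acid-buffered fluoride desilylation removes the aryl silyl ether, the silylene and the TES ether at near-neutral pH, avoiding both acid ionisation at C1' and base-induced β-elimination that would aromatise ring B.

## Compound list

1 | 2-bromo-5-methylphenol | Cc1ccc(Br)c(O)c1 | starting material
2 | 6-bromo-2-(hydroxymethyl)-3-methylphenol (magnesium salt, not isolated) | Cc1ccc(Br)c(O)c1CO | intermediate
3 | 3-bromo-2-hydroxy-6-methylbenzaldehyde | Cc1ccc(Br)c(O)c1C=O | intermediate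
4 | 3-bromo-2-methoxy-6-methylbenzaldehyde | Cc1ccc(Br)c(OC)c1C=O | intermediate
5 | 3-bromo-2-methoxy-6-methylbenzoic acid | Cc1ccc(Br)c(OC)c1C(=O)O | intermediate
6 | methyl 3-bromo-2-methoxy-6-methylbenzoate | Cc1ccc(Br)c(OC)c1C(=O)OC | intermediate
7 | (E)-4-methoxypent-3-en-2-one | CO/C(C)=C/C(C)=O | starting material
8 | [4-bromo-3-methoxy-2-(methoxycarbonyl)phenyl]methyllithium (not isolated) | [Li]Cc1ccc(Br)c(OC)c1C(=O)OC | intermediate
9 | methyl 3-bromo-2-methoxy-6-(2-methoxy-2-methyl-4-oxopentyl)benzoate (lithium enolate, not isolated) | COC(=O)c1c(OC)c(Br)ccc1CC(C)(OC)CC(C)=O | intermediate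
10 | 2-acetyl-7-bromo-3,8-dimethoxy-3-methyl-3,4-dihydronaphthalen-1(2H)-one (lithium enolate, not isolated) | CC(=O)C1C(=O)c2c(OC)c(Br)ccc2CC1(C)OC | intermediate
11 | 1-(7-bromo-1-hydroxy-8-methoxy-3-methylnaphthalen-2-yl)ethan-1-one | CC(=O)c1c(C)cc2ccc(Br)c(OC)c2c1O | intermediate
12 | 1-(7-bromo-1,8-dihydroxy-3-methylnaphthalen-2-yl)ethan-1-one | CC(=O)c1c(C)cc2ccc(Br)c(O)c2c1O | intermediate
13 | 1-[7-bromo-1,8-(di-tert-butylsilanediyldioxy)-3-methylnaphthalen-2-yl]ethan-1-one | CC(=O)c1c(C)cc2ccc(Br)c3O[Si](C(C)(C)C)(C(C)(C)C)Oc1c23 | intermediate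
14 | 1-[1,8-(di-tert-butylsilanediyldioxy)-3-methyl-7-(4,4,5,5-tetramethyl-1,3,2-dioxaborolan-2-yl)naphthalen-2-yl]ethan-1-one | CC(=O)c1c(C)cc2ccc(B4OC(C)(C)C(C)(C)O4)c3O[Si](C(C)(C)C)(C(C)(C)C)Oc1c23 | intermediate
15 | 2-bromo-5-iodophenol | Oc1cc(I)ccc1Br | starting material
16 | 6-bromo-2-(hydroxymethyl)-3-iodophenol (magnesium salt, not isolated) | OCc1c(I)ccc(Br)c1O | intermediate
17 | 3-bromo-2-hydroxy-6-iodobenzaldehyde | O=Cc1c(I)ccc(Br)c1O | intermediate
18 | 3-bromo-6-iodo-2-[(triisopropylsilyl)oxy]benzaldehyde | O=Cc1c(I)ccc(Br)c1O[Si](C(C)C)(C(C)C)C(C)C | intermediate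
19 | 3-bromo-2-[(triisopropylsilyl)oxy]-6-vinylbenzaldehyde | C=Cc1ccc(Br)c(O[Si](C(C)C)(C(C)C)C(C)C)c1C=O | intermediate
20 | 3-(NpSi)-2-[(triisopropylsilyl)oxy]-6-vinylbenzaldehyde | CC(=O)c1c(C)cc2ccc(-c4ccc(C=C)c(C=O)c4O[Si](C(C)C)(C(C)C)C(C)C)c3O[Si](C(C)(C)C)(C(C)(C)C)Oc1c23 | intermediate
21 | 3-methylbut-3-enoic acid | C=C(C)CC(=O)O | starting material
22 | (S)-4-benzyloxazolidin-2-one | O=C1N[C@@H](Cc2ccccc2)CO1 | starting material
23 | 3-methylbut-3-enoic pivalic anhydride (not isolated) | C=C(C)CC(=O)OC(=O)C(C)(C)C | intermediate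
24 | lithium salt of (S)-4-benzyloxazolidin-2-one (not isolated) | [Li]N1[C@@H](Cc2ccccc2)COC1=O | intermediate
25 | (S)-4-benzyl-3-(3-methylbut-3-enoyl)oxazolidin-2-one | C=C(C)CC(=O)N1[C@@H](Cc2ccccc2)COC1=O | intermediate
26 | trimethylsilyl ether of 27 (not isolated) | CC(=O)c1c(C)cc2ccc(-c4ccc(C=C)c([C@@H](O[Si](C)(C)C)[C@H](C(=O)N5[C@@H](Cc6ccccc6)COC5=O)C(C)=C)c4O[Si](C(C)C)(C(C)C)C(C)C)c3O[Si](C(C)(C)C)(C(C)(C)C)Oc1c23 | intermediate
27 | (4S)-4-benzyl-3-{(2R)-2-[(S)-hydroxy(ArB)methyl]-3-methylbut-3-enoyl}oxazolidin-2-one | CC(=O)c1c(C)cc2ccc(-c4ccc(C=C)c([C@@H](O)[C@H](C(=O)N5[C@@H](Cc6ccccc6)COC5=O)C(C)=C)c4O[Si](C(C)C)(C(C)C)C(C)C)c3O[Si](C(C)(C)C)(C(C)(C)C)Oc1c23 | intermediate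
28 | (4S)-4-benzyl-3-{(2R)-3-methyl-2-[(S)-(ArB)(triethylsilyloxy)methyl]but-3-enoyl}oxazolidin-2-one | CC(=O)c1c(C)cc2ccc(-c4ccc(C=C)c([C@@H](O[Si](CC)(CC)CC)[C@H](C(=O)N5[C@@H](Cc6ccccc6)COC5=O)C(C)=C)c4O[Si](C(C)C)(C(C)C)C(C)C)c3O[Si](C(C)(C)C)(C(C)(C)C)Oc1c23 | intermediate
29 | S-ethyl (2R)-3-methyl-2-[(S)-(ArB)(triethylsilyloxy)methyl]but-3-enethioate | CC(=O)c1c(C)cc2ccc(-c4ccc(C=C)c([C@@H](O[Si](CC)(CC)CC)[C@H](C(=O)SCC)C(C)=C)c4O[Si](C(C)C)(C(C)C)C(C)C)c3O[Si](C(C)(C)C)(C(C)(C)C)Oc1c23 | intermediate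
30 | (3R)-4-methyl-3-[(S)-(ArB)(triethylsilyloxy)methyl]pent-4-en-2-one | CC(=O)c1c(C)cc2ccc(-c4ccc(C=C)c([C@@H](O[Si](CC)(CC)CC)[C@H](C(C)=O)C(C)=C)c4O[Si](C(C)C)(C(C)C)C(C)C)c3O[Si](C(C)(C)C)(C(C)(C)C)Oc1c23 | intermediate
31 | 1-{(1S,2R)-7-(NpSi)-3-methyl-1-[(triethylsilyl)oxy]-8-[(triisopropylsilyl)oxy]-1,2-dihydronaphthalen-2-yl}ethan-1-one | CC(=O)c1c(C)cc2ccc(-c4ccc5c(c4O[Si](C(C)C)(C(C)C)C(C)C)[C@@H](O[Si](CC)(CC)CC)[C@H](C(C)=O)C(C)=C5)c3O[Si](C(C)(C)C)(C(C)(C)C)Oc1c23 | intermediate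
32 | 1-[(1S,2R)-7-(2-acetyl-1,8-dihydroxy-3-methylnaphthalen-7-yl)-1,8-dihydroxy-3-methyl-1,2-dihydronaphthalen-2-yl]ethan-1-one | CC(=O)c1c(C)cc2ccc(-c3ccc4c(c3O)[C@@H](O)[C@H](C(C)=O)C(C)=C4)c(O)c2c1O | target

## Summary

Total steps: 19. Longest linear sequence: 15 (steps 1–8, 12, 14–19).

The three steps most likely to fail:

**Step 14 (anti-aldol of a 2,6-disubstituted aldehyde with a dienolate).** The aldehyde is hindered and this donor is an extension of the usual propionyl scope. The fallback sets out from 20 and replaces the magnesium-chelate direct aldol with a preformed boron enolate attacking a Lewis-acid-activated aldehyde through an open transition state, using the same auxiliary. Anhydride 23 is coupled with (S)-4-benzyloxazolidin-2-one (Et3N, LiCl, THF) to give (S)-4-benzyl-3-(3-methylbut-3-enoyl)oxazolidin-2-one F1. Bu2BOTf/i-Pr2NEt (CH2Cl2, −78 °C) converts it into the Z-dibutylboron dienolate F2, which is added to 20 precomplexed with Et2AlCl. Attack on the enolate face away from the benzyl group gives the anti adduct with the (S)-auxiliary F3, carrying the same (S)-carbinol and (R)-α centres as 27. TESOTf gives the triethylsilyl ether F4, and LiSEt cleavage returns to the route at thioester 29.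

**Step 5 (Michael–Claisen annulation).** Proton transfer from the enolisable methyl ketone of 7, or 1,2-addition, can compete with conjugate addition. The fallback sets out from 6 and adds its anion 8 to methyl (E)-3-methoxybut-2-enoate, an acceptor without a ketone. The Michael adduct methyl 3-bromo-2-methoxy-6-(2-methoxy-4-methoxy-2-methyl-4-oxobutyl)benzoate F5 closes to methyl 7-bromo-3,8-dimethoxy-3-methyl-1-oxo-1,2,3,4-tetrahydronaphthalene-2-carboxylate F6, which loses methanol to give methyl 7-bromo-1-hydroxy-8-methoxy-3-methyl-2-naphthoate F7. Saponification (KOH, aq. EtOH, reflux) gives 7-bromo-1-hydroxy-8-methoxy-3-methyl-2-naphthoic acid F8, and excess MeLi (THF, 0 °C) adds once to the lithium carboxylate to return to the route at ketone 11.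

**Step 19 (global desilylation of the elimination-prone dihydronaphthalenol).** Loss of the C1' oxygen would aromatise ring B irreversibly. The fallback sets out from 30 and inverts the order of the last two operations: buffered fluoride (TBAF/AcOH, THF) first gives the fully desilylated acyclic diene (3R)-3-[(S)-hydroxy{3-(2-acetyl-1,8-dihydroxy-3-methylnaphthalen-7-yl)-2-hydroxy-6-vinylphenyl}methyl]-4-methylpent-4-en-2-one F9. Ring-closing metathesis of F9 (second-generation Grubbs catalyst, CH2Cl2, 40 °C) then forms ring B as the final, neutral step and arrives directly at 32.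

## Further compounds

F1 | step 14 | (S)-4-benzyl-3-(3-methylbut-3-enoyl)oxazolidin-2-one (identical to 25) | C=C(C)CC(=O)N1[C@@H](Cc2ccccc2)COC1=O
F2 | step 14 | Z-dibutylboron dienolate of F1 | C=C(C)/C=C(\OB(CCCC)CCCC)N1[C@@H](Cc2ccccc2)COC1=O
F3 | step 14 | (4S)-4-benzyl-3-{(2R)-2-[(S)-hydroxy(ArB)methyl]-3-methylbut-3-enoyl}oxazolidin-2-one (identical to 27) | CC(=O)c1c(C)cc2ccc(-c4ccc(C=C)c([C@@H](O)[C@H](C(=O)N5[C@@H](Cc6ccccc6)COC5=O)C(C)=C)c4O[Si](C(C)C)(C(C)C)C(C)C)c3O[Si](C(C)(C)C)(C(C)(C)C)Oc1c23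
F4 | step 14 | triethylsilyl ether of F3 (identical to 28) | CC(=O)c1c(C)cc2ccc(-c4ccc(C=C)c([C@@H](O[Si](CC)(CC)CC)[C@H](C(=O)N5[C@@H](Cc6ccccc6)COC5=O)C(C)=C)c4O[Si](C(C)C)(C(C)C)C(C)C)c3O[Si](C(C)(C)C)(C(C)(C)C)Oc1c23
F5 | step 5 | methyl 3-bromo-2-methoxy-6-(2-methoxy-4-methoxy-2-methyl-4-oxobutyl)benzoate | COC(=O)CC(C)(OC)Cc1ccc(Br)c(OC)c1C(=O)OC
F6 | step 5 | methyl 7-bromo-3,8-dimethoxy-3-methyl-1-oxo-1,2,3,4-tetrahydronaphthalene-2-carboxylate | COC(=O)C1C(=O)c2c(OC)c(Br)ccc2CC1(C)OC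
F7 | step 5 | methyl 7-bromo-1-hydroxy-8-methoxy-3-methyl-2-naphthoate | COC(=O)c1c(C)cc2ccc(Br)c(OC)c2c1O
F8 | step 5 | 7-bromo-1-hydroxy-8-methoxy-3-methyl-2-naphthoic acid | OC(=O)c1c(C)cc2ccc(Br)c(OC)c2c1O
F9 | step 19 | (3R)-3-[(S)-hydroxy{3-(2-acetyl-1,8-dihydroxy-3-methylnaphthalen-7-yl)-2-hydroxy-6-vinylphenyl}methyl]-4-methylpent-4-en-2-one | CC(=O)c1c(C)cc2ccc(-c3ccc(C=C)c([C@@H](O)[C@H](C(C)=O)C(C)=C)c3O)c(O)c2c1O
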